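Amounts first: the flask holds 11 mM of each mirror-image substrate against 8.80 mM of partner, with 2.20 mM of protic impurity beside them.

common to all: left-handed substrate 11 mM; right-handed substrate 11 mM

| flask | partner | protic impurity | precatalyst | remark | time |
|---|---|---|---|---|---|
| Tuesday's | 8.8 mM (in portions, 3) | 2.2 mM | 28 µM | run made earlier; portions every 80 min |  |
| Friday's | 8.8 mM (in portions, 3) | 2.2 mM | 110 µM | run made earlier; portions every 80 min |  |
| flask | 8.80 mM (in portions, 3) | 2.20 mM | 55 µM | the portions of partner follow each other after 80 min, the first at the start | 6.0 d |

| run | time / d | left-handed substrate / % | left-handed product / % |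
|---|---|---|---|
| Tuesday's | 0.333 | 47.9 | 2.8 |
| Tuesday's | 0.833 | 38.2 | 11.5 |
| Tuesday's | 1.67 | 30.8 | 19.8 |
| Tuesday's | 2.50 | 27.5 | 22.8 |
| Tuesday's | 4.00 | 25.3 | 24.7 |
| Tuesday's | 5.00 | 25.3 | 24.4 |
| Tuesday's | 6.00 | 23.7 | 25.7 |
| Friday's | 0.333 | 40.7 | 9.8 |
| Friday's | 0.833 | 28.8 | 22.0 |
| Friday's | 1.67 | 25.1 | 25.2 |
| Friday's | 2.50 | 25.4 | 25.4 |
| Friday's | 4.00 | 24.5 | 24.8 |
| Friday's | 5.00 | 24.8 | 25.5 |
| Friday's | 6.00 | 24.7 | 25.8 |

(scatter of a reading: 0.5 percentage points)

- at 6.0 d, what has stopped the reaction, if anything has (all of the left-handed substrate has reacted / the partner has run out first / forward and back rates have come level / it is still moving / no working catalyst is left)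
- share of the left-handed substrate and right-handed substrate together used up at 6.0 d
- left-handed product at 6.0 d, in percent of the left-handed substrate and right-handed substrate together charged

- free catalyst is single-handed; left-handed substrate and right-handed substrate are mirror images of each other, charged as a racemate, each of them at the stated concentration
- the reaction counts as stopped when no species that holds the left-handed substrate and right-handed substrate together changes by six tenths of a point or more over the second half of the time

The bench rule of thumb counts one partner for each substrate used up, which makes partner the limiting reagent and caps conversion at the ratio of the charges: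

ceiling = [partner] / ([left-handed substrate] + [right-handed substrate]) = 40.0 %

The rule reaches its border where something else also takes partner. Here the ratio [protic impurity]/[partner] is 25.0 %, so a quarter of the partner is lost if the impurity consumes it one to one and ahead of the catalyst. This reckoning assumes that quench, and counts it as finished early:

usable = ([partner] − [protic impurity]) / ([left-handed substrate] + [right-handed substrate]) = 30.0 %

This usable partner is the partner left after the quench, in percent of both substrates together. Tuesday's run, with 28 µM of precatalyst, reads 25.7 % of left-handed product at its last point, and Friday's run, with 110 µM, reads 25.8 %. Friday's reading is below the usable partner by 4.2 percentage points, which leaves room for a product that the readings do not show. The reckoning here therefore commits to a conversion of 30.0 % in the flask, stopped by partner.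

The forecast differs. It gives forward and back rates have come level, with conversion 25 % and left-handed product 25.2 %, and in its words “partner is probably not limiting, and the stop looks like equilibrium”.

The flask gives the partner has run out first, with conversion 29.8 % and left-handed product 25.3 %.

    partner + catalyst intermediate B → free catalyst + right-handed product (k = 9.08 M⁻¹ min⁻¹)
    partner + catalyst intermediate A → free catalyst + left-handed product (k = 154 M⁻¹ min⁻¹)
    partner + precatalyst → free catalyst + spent reagent (k = 0.268 M⁻¹ min⁻¹)
    free catalyst → spent catalyst (k = 7.02 × 10⁻⁴ min⁻¹)
    free catalyst + left-handed substrate ⇌ catalyst intermediate A (K = 120 M⁻¹, k = 1710 M⁻¹ min⁻¹)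
    partner + protic impurity → quenched reagent (k = 23.1 M⁻¹ min⁻¹)
    free catalyst + right-handed substrate ⇌ catalyst intermediate B (K = 263 M⁻¹, k = 16100 M⁻¹ min⁻¹)

In the flask, 0.11 % of the charged partner stands at the end, and the right-handed product, at 4.47 %, joins the left-handed product to make a conversion that meets the usable partner of 30.0 %. The largest single effect on the left-handed product, which holds more of that conversion than the right-handed product, comes from the back reaction of catalyst intermediate B to free catalyst + right-handed substrate, since the same run with that back reaction struck out holds 0.140 % of left-handed product instead of 25.3 % and no longer ends by the same stop. In the neighbouring flask with 0.88 mM of protic impurity, the usable partner comes to 36.0 %, and that flask reaches a conversion of 35.7 %.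

The readings stem from a simulated flask for an exercise; the scatter is artificial.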